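The plan cuts the exo-methylene carbinol of the side chain: the bond between the 1,1-disubstituted alkene carbon C6 of the hept-6-en-3-one chain (the carbon bonded to C5 of the oxabicycloheptene ring) and the carbinol carbon C5. A Nozaki–Hiyama–Kishi coupling makes this bond, the 2-substituted allylic alcohol and its hydroxyl stereocentre in one chemoselective operation, exploiting the C7=C6–C5(OH) unit next to the C4 methyl stereocentre. Its precursors are enol triflate 28 of a cyclohexadienyl pyranone, built by a lactate-controlled 6π-electrocyclisation, and dioxolane-masked (R)-2-methyl-3-oxopentanal 12. Ketal hydrolysis and face-selective epoxidation of the ring diene finish the synthesis.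

Key step: step 20

Remark (assumption on the chemistry): in the A(1,3)-locked triene 24 the disrotatory sense that turns the methyl group, not the silyloxy group, of the lactate-derived centre toward the incoming pyranone terminus is taken as favoured; this fixes ethyl (S)-lactate as the source of ring chirality.

Step 1
Reactants: 1 methyl 2-methyl-3-oxopentanoate; 2 N-methoxy-N-methylpropanamide
Product: 3 methyl 2,4-dimethyl-3,5-dioxoheptanoate
Conditions: NaH, THF, 0 °C; n-BuLi, 0 °C; then 2, 0 °C to rt; aq. HCl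
Reagents that add atoms: none
Why: β-keto ester dianion acylation (Claisen-type): the terminal carbanion attacks the Weinreb amide and the chelated tetrahedral intermediate prevents over-addition; the two stereocentres are lost in the pyranone and need no control.

Step 2
Reactants: 3 methyl 2,4-dimethyl-3,5-dioxoheptanoate
Product: 4 6-ethyl-4-hydroxy-3,5-dimethyl-2H-pyran-2-one
Conditions: DBU, PhMe, 80 °C; aq. HCl
Reagents that add atoms: none
Why: base-mediated lactonisation (triketide cyclisation): the 5-enolate oxygen attacks the methyl ester and the product is stabilised as the 4-hydroxy-2-pyranone.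

Step 3
Reactants: 4 6-ethyl-4-hydroxy-3,5-dimethyl-2H-pyran-2-one
Product: 5 2-ethyl-6-methoxy-3,5-dimethyl-4H-pyran-4-one
Conditions: MeOTf, CH2Cl2, rt
Reagents that add atoms: methyl trifluoromethanesulfonate COS(=O)(=O)C(F)(F)F
Why: regioselective O-methylation: the hard electrophile alkylates the lactone carbonyl oxygen of the neutral hydroxypyranone and proton loss should give the 2-methoxy-4-pyranone, as known for 4-hydroxy-2-pyranones.

Step 4
Reactants: 6 methyl (R)-3-hydroxy-2-methylpropanoate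
Product: 7 methyl (R)-3-(benzyloxy)-2-methylpropanoate
Conditions: BnOC(=NH)CCl3, TfOH (cat.), CH2Cl2–cyclohexane, rt
Reagents that add atoms: benzyl 2,2,2-trichloroacetimidate N=C(OCc1ccccc1)C(Cl)(Cl)Cl
Why: acid-catalysed trichloroacetimidate benzylation avoids base, so the α-stereocentre of the hydroxy ester is neither racemised nor lost by β-elimination.

Step 5
Reactants: 7 methyl (R)-3-(benzyloxy)-2-methylpropanoate
Product: 9 (R)-1-(benzyloxy)-2-methylpentan-3-one, via Weinreb amide 8 (not isolated)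
Conditions: MeNH(OMe)·HCl, i-PrMgCl, THF, −20 °C; then EtMgBr, 0 °C
Reagents that add atoms: ethylmagnesium bromide CC[Mg]Br; N,O-dimethylhydroxylamine hydrochloride CNOC.Cl (amide unit of intermediate 8 only)
Why: magnesium-amide amidation followed by Weinreb ketone synthesis: the chelated tetrahedral intermediate stops at the ketone, and the stereocentre is carried through unchanged.

Step 6
Reactants: 9 (R)-1-(benzyloxy)-2-methylpentan-3-one
Product: 10 2-[(2R)-1-(benzyloxy)propan-2-yl]-2-ethyl-1,3-dioxolane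
Conditions: (TMSOCH2)2, TMSOTf (cat.), CH2Cl2, −78 to −20 °C
Reagents that add atoms: 1,2-bis(trimethylsilyloxy)ethane C[Si](C)(C)OCCO[Si](C)(C)C
Why: TMSOTf-catalysed ketalisation with the bis-silyl ether (Noyori conditions) runs through the oxocarbenium ion at low temperature without enolisation, so the α-methyl stereocentre is kept and the benzyloxy group is not eliminated.

Step 7
Reactants: 10 2-[(2R)-1-(benzyloxy)propan-2-yl]-2-ethyl-1,3-dioxolane
Product: 11 (R)-2-(2-ethyl-1,3-dioxolan-2-yl)propan-1-ol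
Conditions: H2 (1 atm), Pd/C, EtOAc, rt
Reagents that add atoms: none
Why: hydrogenolysis of the benzyl ether under neutral conditions leaves the dioxolane and the stereocentre untouched.

Step 8
Reactants: 11 (R)-2-(2-ethyl-1,3-dioxolan-2-yl)propan-1-ol
Product: 12 (R)-2-(2-ethyl-1,3-dioxolan-2-yl)propanal
Conditions: DMP, pyridine, CH2Cl2, 0 °C
Reagents that add atoms: none
Why: buffered Dess–Martin oxidation should give the α-chiral aldehyde without epimerisation; it is used directly in step 20.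

Step 9
Reactants: 13 ethyl (S)-2-hydroxypropanoate
Product: 14 ethyl (S)-2-[(tert-butyldimethylsilyl)oxy]propanoate
Conditions: TBSCl, imidazole, DMF, rt
Reagents that add atoms: tert-butyldimethylsilyl chloride CC(C)(C)[Si](C)(C)Cl
Why: standard silyl ether formation; the bulky silyloxy group later serves as the facial control element.

Step 10
Reactants: 14 ethyl (S)-2-[(tert-butyldimethylsilyl)oxy]propanoate
Product: 15 (S)-2-[(tert-butyldimethylsilyl)oxy]propanal
Conditions: DIBAL-H, CH2Cl2, −78 °C; aq. potassium sodium tartrate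
Reagents that add atoms: none
Why: DIBAL-H partial reduction: the tetrahedral aluminate of an α-silyloxy ester is stable at −78 °C and releases the aldehyde only on work-up, without racemisation.

Step 11
Reactants: 15 (S)-2-[(tert-butyldimethylsilyl)oxy]propanal; 16 2-(triphenylphosphoranylidene)propanal
Product: 17 (S,E)-4-[(tert-butyldimethylsilyl)oxy]-2-methylpent-2-enal
Conditions: PhMe, 90 °C
Reagents that add atoms: none
Why: Wittig olefination with a stabilised formyl ylide gives the (E)-trisubstituted enal under thermodynamic control of the betaine/oxaphosphetane.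

Step 12
Reactants: 17 (S,E)-4-[(tert-butyldimethylsilyl)oxy]-2-methylpent-2-enal; 18 ethyl 2-[bis(2,2,2-trifluoroethoxy)phosphoryl]propanoate
Product: 19 ethyl (2Z,4E,6S)-6-[(tert-butyldimethylsilyl)oxy]-2,4-dimethylhepta-2,4-dienoate
Conditions: KHMDS, 18-crown-6, THF, −78 °C
Reagents that add atoms: none
Why: Still–Gennari olefination: fast, irreversible elimination from the kinetic adduct of the electron-poor phosphonate should give the (Z)-trisubstituted enoate needed for ring closure.

Step 13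
Reactants: 19 ethyl (2Z,4E,6S)-6-[(tert-butyldimethylsilyl)oxy]-2,4-dimethylhepta-2,4-dienoate
Product: 20 (2Z,4E,6S)-6-[(tert-butyldimethylsilyl)oxy]-2,4-dimethylhepta-2,4-dien-1-ol
Conditions: DIBAL-H, CH2Cl2, −78 °C
Reagents that add atoms: none
Why: DIBAL-H 1,2-reduction of the enoate to the allylic alcohol leaves both alkene geometries intact.

Step 14
Reactants: 20 (2Z,4E,6S)-6-[(tert-butyldimethylsilyl)oxy]-2,4-dimethylhepta-2,4-dien-1-ol
Product: 21 (2Z,4E,6S)-6-[(tert-butyldimethylsilyl)oxy]-2,4-dimethylhepta-2,4-dienal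
Conditions: MnO2, CH2Cl2, rt, dark
Reagents that add atoms: none
Why: MnO2 allylic oxidation is neutral, so Z-to-E isomerisation of the labile (Z)-enal is avoided; the aldehyde is used at once.

Step 15
Reactants: 5 2-ethyl-6-methoxy-3,5-dimethyl-4H-pyran-4-one; 21 (2Z,4E,6S)-6-[(tert-butyldimethylsilyl)oxy]-2,4-dimethylhepta-2,4-dienal
Product: 22 2-[(4Z,6E,8S)-8-[(tert-butyldimethylsilyl)oxy]-3-hydroxy-4,6-dimethylnona-4,6-dien-2-yl]-6-methoxy-3,5-dimethyl-4H-pyran-4-one (diastereomer mixture at C2/C3)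
Conditions: LiHMDS, THF, −78 °C; then 21
Reagents that add atoms: none
Why: vinylogous aldol addition: LiHMDS deprotonates the CH2 of the 2-ethyl group (vinylogous enolate of the pyranone), which adds 1,2 to the aldehyde; the two new stereocentres are removed in step 16.

Step 16
Reactants: 22 2-[(4Z,6E,8S)-8-[(tert-butyldimethylsilyl)oxy]-3-hydroxy-4,6-dimethylnona-4,6-dien-2-yl]-6-methoxy-3,5-dimethyl-4H-pyran-4-one
Product: 25 2-[(1R,6S)-6-{(1S)-1-[(tert-butyldimethylsilyl)oxy]ethyl}-1,3,5-trimethylcyclohexa-2,4-dien-1-yl]-6-methoxy-3,5-dimethyl-4H-pyran-4-one, via allylic acetate 23 (not isolated), via (2E,4Z,6E)-triene 24 (not isolated)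
Conditions: Ac2O, Et3N, DMAP, CH2Cl2, 0 °C; then DBU, PhMe, rt to 80 °C, dark
Reagents that add atoms: acetic anhydride CC(=O)OC(C)=O (acetyl group of intermediate 23 only)
Why: E1cB elimination through the vinylogous pyranone enolate gives the thermodynamic (E)-alkene, and the (2E,4Z,6E)-triene then undergoes thermal disrotatory 6π-electrocyclisation, which places the two outside groups (pyranone on C1, silyloxyethyl on C6) cis, while the lactate-derived centre, locked by A(1,3) strain with the C5 methyl so that its hydrogen eclipses the alkene, should favour the rotation that turns its methyl rather than its silyloxy group toward the incoming pyranone terminus, setting (1R,6S).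

Step 17
Reactants: 25 2-[(1R,6S)-6-{(1S)-1-[(tert-butyldimethylsilyl)oxy]ethyl}-1,3,5-trimethylcyclohexa-2,4-dien-1-yl]-6-methoxy-3,5-dimethyl-4H-pyran-4-one
Product: 26 2-[(1R,6S)-6-[(1S)-1-hydroxyethyl]-1,3,5-trimethylcyclohexa-2,4-dien-1-yl]-6-methoxy-3,5-dimethyl-4H-pyran-4-one
Conditions: TBAF, THF, 0 °C to rt
Reagents that add atoms: none
Why: fluoride desilylation; the 2-methoxy-4-pyranone and the diene tolerate TBAF at this temperature.

Step 18
Reactants: 26 2-[(1R,6S)-6-[(1S)-1-hydroxyethyl]-1,3,5-trimethylcyclohexa-2,4-dien-1-yl]-6-methoxy-3,5-dimethyl-4H-pyran-4-one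
Product: 27 2-[(1R,6S)-6-acetyl-1,3,5-trimethylcyclohexa-2,4-dien-1-yl]-6-methoxy-3,5-dimethyl-4H-pyran-4-one
Conditions: DMP, pyridine, CH2Cl2, 0 °C
Reagents that add atoms: none
Why: buffered Dess–Martin oxidation erases the controlling carbinol centre and gives the methyl ketone without epimerising the adjacent ring methine.

Step 19
Reactants: 27 2-[(1R,6S)-6-acetyl-1,3,5-trimethylcyclohexa-2,4-dien-1-yl]-6-methoxy-3,5-dimethyl-4H-pyran-4-one
Product: 28 1-[(1S,6R)-6-(6-methoxy-3,5-dimethyl-4-oxo-4H-pyran-2-yl)-2,4,6-trimethylcyclohexa-2,4-dien-1-yl]ethenyl trifluoromethanesulfonate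
Conditions: KHMDS, THF, −78 °C; then PhNTf2, −78 to 0 °C
Reagents that add atoms: N-phenylbis(trifluoromethanesulfonimide) O=S(=O)(N(c1ccccc1)S(=O)(=O)C(F)(F)F)C(F)(F)F
Why: kinetic enolisation at the methyl group (far less hindered than the ring methine flanked by a quaternary carbon) and O-triflation should give the 2-triflyloxy-1-alkene (enol triflate formation).

Step 20
Reactants: 28 1-[(1S,6R)-6-(6-methoxy-3,5-dimethyl-4-oxo-4H-pyran-2-yl)-2,4,6-trimethylcyclohexa-2,4-dien-1-yl]ethenyl trifluoromethanesulfonate; 12 (R)-2-(2-ethyl-1,3-dioxolan-2-yl)propanal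
Product: 29 2-[(1R,6R)-6-{(3R,4R)-4-(2-ethyl-1,3-dioxolan-2-yl)-3-hydroxypent-1-en-2-yl}-1,3,5-trimethylcyclohexa-2,4-dien-1-yl]-6-methoxy-3,5-dimethyl-4H-pyran-4-one
Conditions: CrCl2 (5 equiv), NiCl2 (2 mol %), DMF, rt
Reagents that add atoms: none
Why: Ni(0), formed in situ from NiCl2 and Cr(II), inserts into the alkenyl C–OTf bond of 28, and transmetalation gives an alkenylchromium(III) species that adds 1,2 to the aldehyde of 12, forming the bond between alkene carbon C2 and carbinol carbon C3 of the pentenyl unit (Nozaki–Hiyama–Kishi reaction, the standard entry to 2-substituted allylic alcohols from 2-halo- or 2-triflyloxy-1-alkenes). No ring is closed. The new carbinol stereocentre is controlled by the α-methyl stereocentre of 12: in DMF, which saturates Cr(III) and suppresses chelation, the quaternary dioxolane carbon is the large Felkin–Anh group, and attack anti to it should give the 3,4-syn (3R,4R) alcohol. The step needs chemoselectivity for the aldehyde over the pyranone carbonyl and the diene, which the low basicity and aldehyde preference of organochromium reagents secure. It also needs the α-stereocentre of 12 and the ring stereocentres of 28 to survive, which the neutral, non-enolising conditions secure.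

Step 21
Reactants: 29 2-[(1R,6R)-6-{(3R,4R)-4-(2-ethyl-1,3-dioxolan-2-yl)-3-hydroxypent-1-en-2-yl}-1,3,5-trimethylcyclohexa-2,4-dien-1-yl]-6-methoxy-3,5-dimethyl-4H-pyran-4-one
Product: 30 (4R,5R)-5-hydroxy-6-[(1R,6R)-6-(6-methoxy-3,5-dimethyl-4-oxo-4H-pyran-2-yl)-2,4,6-trimethylcyclohexa-2,4-dien-1-yl]-4-methylhept-6-en-3-one
Conditions: PPTS, acetone–H2O, 45 °C
Reagents that add atoms: water O
Why: acid-catalysed ketal hydrolysis; PPTS should be mild enough to spare the allylic alcohol and the diene and to avoid dehydration or epimerisation of the β-hydroxy ketone.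

Step 22
Reactants: 30 (4R,5R)-5-hydroxy-6-[(1R,6R)-6-(6-methoxy-3,5-dimethyl-4-oxo-4H-pyran-2-yl)-2,4,6-trimethylcyclohexa-2,4-dien-1-yl]-4-methylhept-6-en-3-one
Product: 31 (4R,5R)-5-hydroxy-6-[(1R,4R,5R,6S)-4-(6-methoxy-3,5-dimethyl-4-oxo-4H-pyran-2-yl)-2,4,6-trimethyl-7-oxabicyclo[4.1.0]hept-2-en-5-yl]-4-methylhept-6-en-3-one
Conditions: DMDO, acetone, −40 to −20 °C
Reagents that add atoms: dimethyldioxirane CC1(C)OO1
Why: dioxirane epoxidation under neutral conditions should attack the most electron-rich and accessible alkene, the ring C2=C3 bond remote from the quaternary carbon, from the face anti to the C1 side chain and the C6 pyranone (the face carrying C1–H and C6–CH3), which sets both epoxide stereocentres; the electron-poorer exocyclic alkene and the pyranone react more slowly.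

Compound list
1 | methyl 2-methyl-3-oxopentanoate (racemic) | CCC(=O)C(C)C(=O)OC | starting material
2 | N-methoxy-N-methylpropanamide | CCC(=O)N(C)OC | starting material
3 | methyl 2,4-dimethyl-3,5-dioxoheptanoate (stereoisomer and tautomer mixture) | CCC(=O)C(C)C(=O)C(C)C(=O)OC | intermediate
4 | 6-ethyl-4-hydroxy-3,5-dimethyl-2H-pyran-2-one | CCC1=C(C)C(O)=C(C)C(=O)O1 | intermediate
5 | 2-ethyl-6-methoxy-3,5-dimethyl-4H-pyran-4-one | CCc1oc(OC)c(C)c(=O)c1C | intermediate
6 | methyl (R)-3-hydroxy-2-methylpropanoate | OC[C@@H](C)C(=O)OC | starting material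
7 | methyl (R)-3-(benzyloxy)-2-methylpropanoate | c1ccccc1COC[C@@H](C)C(=O)OC | intermediate
8 | (R)-3-(benzyloxy)-N-methoxy-N,2-dimethylpropanamide | c1ccccc1COC[C@@H](C)C(=O)N(C)OC | intermediate (not isolated)
9 | (R)-1-(benzyloxy)-2-methylpentan-3-one | c1ccccc1COC[C@@H](C)C(=O)CC | intermediate
10 | 2-[(2R)-1-(benzyloxy)propan-2-yl]-2-ethyl-1,3-dioxolane | c1ccccc1COC[C@@H](C)C2(CC)OCCO2 | intermediate
11 | (R)-2-(2-ethyl-1,3-dioxolan-2-yl)propan-1-ol | OC[C@@H](C)C1(CC)OCCO1 | intermediate
12 | (R)-2-(2-ethyl-1,3-dioxolan-2-yl)propanal | O=C[C@@H](C)C1(CC)OCCO1 | intermediate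
13 | ethyl (S)-2-hydroxypropanoate (ethyl (S)-lactate) | C[C@H](O)C(=O)OCC | starting material
14 | ethyl (S)-2-[(tert-butyldimethylsilyl)oxy]propanoate | C[C@H](O[Si](C)(C)C(C)(C)C)C(=O)OCC | intermediate
15 | (S)-2-[(tert-butyldimethylsilyl)oxy]propanal | C[C@H](O[Si](C)(C)C(C)(C)C)C=O | intermediate
16 | 2-(triphenylphosphoranylidene)propanal | CC(C=O)=P(c1ccccc1)(c1ccccc1)c1ccccc1 | starting material
17 | (S,E)-4-[(tert-butyldimethylsilyl)oxy]-2-methylpent-2-enal | C[C@H](O[Si](C)(C)C(C)(C)C)/C=C(\C)C=O | intermediate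
18 | ethyl 2-[bis(2,2,2-trifluoroethoxy)phosphoryl]propanoate | CCOC(=O)C(C)P(=O)(OCC(F)(F)F)OCC(F)(F)F | starting material
19 | ethyl (2Z,4E,6S)-6-[(tert-butyldimethylsilyl)oxy]-2,4-dimethylhepta-2,4-dienoate | C[C@H](O[Si](C)(C)C(C)(C)C)/C=C(\C)/C=C(/C)C(=O)OCC | intermediate
20 | (2Z,4E,6S)-6-[(tert-butyldimethylsilyl)oxy]-2,4-dimethylhepta-2,4-dien-1-ol | C[C@H](O[Si](C)(C)C(C)(C)C)/C=C(\C)/C=C(/C)CO | intermediate
21 | (2Z,4E,6S)-6-[(tert-butyldimethylsilyl)oxy]-2,4-dimethylhepta-2,4-dienal | C[C@H](O[Si](C)(C)C(C)(C)C)/C=C(\C)/C=C(/C)C=O | intermediate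
22 | 2-[(4Z,6E,8S)-8-[(tert-butyldimethylsilyl)oxy]-3-hydroxy-4,6-dimethylnona-4,6-dien-2-yl]-6-methoxy-3,5-dimethyl-4H-pyran-4-one (mixture at C2/C3) | COc1oc(C(C)C(O)/C(C)=C\C(C)=C\[C@H](C)O[Si](C)(C)C(C)(C)C)c(C)c(=O)c1C | intermediate
23 | 3-O-acetate of 22 (allylic acetate) | COc1oc(C(C)C(OC(C)=O)/C(C)=C\C(C)=C\[C@H](C)O[Si](C)(C)C(C)(C)C)c(C)c(=O)c1C | intermediate (not isolated)
24 | 2-[(2E,4Z,6E,8S)-8-[(tert-butyldimethylsilyl)oxy]-4,6-dimethylnona-2,4,6-trien-2-yl]-6-methoxy-3,5-dimethyl-4H-pyran-4-one | COc1oc(/C(C)=C/C(C)=C\C(C)=C\[C@H](C)O[Si](C)(C)C(C)(C)C)c(C)c(=O)c1C | intermediate (not isolated)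
25 | 2-[(1R,6S)-6-{(1S)-1-[(tert-butyldimethylsilyl)oxy]ethyl}-1,3,5-trimethylcyclohexa-2,4-dien-1-yl]-6-methoxy-3,5-dimethyl-4H-pyran-4-one | C[C@H](O[Si](C)(C)C(C)(C)C)[C@H]1C(C)=CC(C)=C[C@@]1(C)c1oc(OC)c(C)c(=O)c1C | intermediate
26 | 2-[(1R,6S)-6-[(1S)-1-hydroxyethyl]-1,3,5-trimethylcyclohexa-2,4-dien-1-yl]-6-methoxy-3,5-dimethyl-4H-pyran-4-one | C[C@H](O)[C@H]1C(C)=CC(C)=C[C@@]1(C)c1oc(OC)c(C)c(=O)c1C | intermediate
27 | 2-[(1R,6S)-6-acetyl-1,3,5-trimethylcyclohexa-2,4-dien-1-yl]-6-methoxy-3,5-dimethyl-4H-pyran-4-one | CC(=O)[C@H]1C(C)=CC(C)=C[C@@]1(C)c1oc(OC)c(C)c(=O)c1C | intermediate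
28 | 1-[(1S,6R)-6-(6-methoxy-3,5-dimethyl-4-oxo-4H-pyran-2-yl)-2,4,6-trimethylcyclohexa-2,4-dien-1-yl]ethenyl trifluoromethanesulfonate | C=C(OS(=O)(=O)C(F)(F)F)[C@H]1C(C)=CC(C)=C[C@@]1(C)c1oc(OC)c(C)c(=O)c1C | intermediate
29 | 2-[(1R,6R)-6-{(3R,4R)-4-(2-ethyl-1,3-dioxolan-2-yl)-3-hydroxypent-1-en-2-yl}-1,3,5-trimethylcyclohexa-2,4-dien-1-yl]-6-methoxy-3,5-dimethyl-4H-pyran-4-one | C=C([C@H](O)[C@@H](C)C2(CC)OCCO2)[C@H]1C(C)=CC(C)=C[C@@]1(C)c1oc(OC)c(C)c(=O)c1C | intermediate
30 | (4R,5R)-5-hydroxy-6-[(1R,6R)-6-(6-methoxy-3,5-dimethyl-4-oxo-4H-pyran-2-yl)-2,4,6-trimethylcyclohexa-2,4-dien-1-yl]-4-methylhept-6-en-3-one | C=C([C@H](O)[C@@H](C)C(=O)CC)[C@H]1C(C)=CC(C)=C[C@@]1(C)c1oc(OC)c(C)c(=O)c1C | intermediate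
31 | (4R,5R)-5-hydroxy-6-[(1R,4R,5R,6S)-4-(6-methoxy-3,5-dimethyl-4-oxo-4H-pyran-2-yl)-2,4,6-trimethyl-7-oxabicyclo[4.1.0]hept-2-en-5-yl]-4-methylhept-6-en-3-one (CNP0233636.2) | C=C([C@H](O)[C@@H](C)C(=O)CC)[C@H]1[C@]2(C)O[C@@H]2C(C)=C[C@@]1(C)c1oc(OC)c(C)c(=O)c1C | target

Total step count: 22 steps (pyranone branch steps 1–3, aldehyde branch steps 4–8, main line steps 9–22).
Longest linear sequence: 14 steps (steps 9–22, from ethyl (S)-lactate 13 to 31).

Steps most likely to fail

Step 16. The allylic stereocentre may not discriminate the two disrotatory senses well enough (or may favour the other one), so that the ring-diastereomer forms alongside 25. The fallback uses the lactate centre as a resolving handle instead of a directing group. It sets out from 22, which is eliminated and cyclised as before without relying on selectivity. The resulting mixture of 25 and the ring-diastereomeric silyl ether F1 is desilylated with TBAF, and 26 is separated by chromatography from the ring-diastereomeric alcohol F2, which is a diastereomer and not an enantiomer of 26. The route is rejoined at 26.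

Step 20. Facial selectivity at the aldehyde may be poor (Felkin against anti-Felkin attack of a hindered alkenylchromium), giving a mixture at the carbinol. The fallback sets the carbinol by ketone reduction instead of by the C–C coupling. It sets out from 29 obtained together with the C3-epimeric carbinol F3. Dess–Martin oxidation of the mixture gives the enone F4, and Zn(BH4)2 in Et2O at −30 °C reduces it 1,2 under chelation between the ketone and a dioxolane oxygen, with hydride delivered anti to the α-methyl group, to give the 3,4-syn alcohol. The route is rejoined at 29.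

Step 22. The free allylic hydroxyl may assist epoxidation of the exocyclic alkene, or the oxidant may attack more than one alkene. The fallback removes the hydroxyl assistance by protection. It sets out from 30, which is silylated (TESOTf, 2,6-lutidine, CH2Cl2, −78 °C) to the triethylsilyl ether F5. DMDO epoxidation then gives the silylated epoxide F6, and buffered HF·pyridine in THF/pyridine at 0 °C cleaves the silyl ether. The route is rejoined at 31.

Further compounds
F1 | step 16 | 2-[(1S,6R)-6-{(1S)-1-[(tert-butyldimethylsilyl)oxy]ethyl}-1,3,5-trimethylcyclohexa-2,4-dien-1-yl]-6-methoxy-3,5-dimethyl-4H-pyran-4-one (ring-diastereomer of 25) | C[C@H](O[Si](C)(C)C(C)(C)C)[C@@H]1C(C)=CC(C)=C[C@]1(C)c1oc(OC)c(C)c(=O)c1C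
F2 | step 16 | 2-[(1S,6R)-6-[(1S)-1-hydroxyethyl]-1,3,5-trimethylcyclohexa-2,4-dien-1-yl]-6-methoxy-3,5-dimethyl-4H-pyran-4-one (ring-diastereomer of 26) | C[C@H](O)[C@@H]1C(C)=CC(C)=C[C@]1(C)c1oc(OC)c(C)c(=O)c1C
F3 | step 20 | 2-[(1R,6R)-6-{(3S,4R)-4-(2-ethyl-1,3-dioxolan-2-yl)-3-hydroxypent-1-en-2-yl}-1,3,5-trimethylcyclohexa-2,4-dien-1-yl]-6-methoxy-3,5-dimethyl-4H-pyran-4-one (C3 epimer of 29) | C=C([C@@H](O)[C@@H](C)C2(CC)OCCO2)[C@H]1C(C)=CC(C)=C[C@@]1(C)c1oc(OC)c(C)c(=O)c1C
F4 | step 20 | 2-[(1R,6S)-6-{(4R)-4-(2-ethyl-1,3-dioxolan-2-yl)-3-oxopent-1-en-2-yl}-1,3,5-trimethylcyclohexa-2,4-dien-1-yl]-6-methoxy-3,5-dimethyl-4H-pyran-4-one | C=C(C(=O)[C@@H](C)C2(CC)OCCO2)[C@H]1C(C)=CC(C)=C[C@@]1(C)c1oc(OC)c(C)c(=O)c1C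
F5 | step 22 | triethylsilyl ether of 30 at the C5 hydroxyl | C=C([C@H](O[Si](CC)(CC)CC)[C@@H](C)C(=O)CC)[C@H]1C(C)=CC(C)=C[C@@]1(C)c1oc(OC)c(C)c(=O)c1C
F6 | step 22 | triethylsilyl ether of 31 at the C5 hydroxyl | C=C([C@H](O[Si](CC)(CC)CC)[C@@H](C)C(=O)CC)[C@H]1[C@]2(C)O[C@@H]2C(C)=C[C@@]1(C)c1oc(OC)c(C)c(=O)c1C
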